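Its constants are made up; the run is a simulation.

The constants say how long a turn of the catalyst takes and the gas says how much X arrives, so I began by setting the two side by side.

the same everywhere: D 3.0 M; Q 200 mM (held); Z 300 mM
- epsilon: time 20 h
- beta: time 12 h

    X + Z ⇌ X.Z (K1 = 153 M⁻¹, k1 = 0.213 M⁻¹ min⁻¹)
    D + X.Z → D.X.Z (k2 = 0.173 M⁻¹ min⁻¹)
    D.X.Z ⇌ L (K3 = 2.2, k3 = 0.0407 min⁻¹)
    L → Z + E (k4 = 0.159 min⁻¹)
    Q ⇌ X, rate k5*(csat - [X]) (k5 = 0.0173 min⁻¹, csat = 200 mM)

- at the start none of X is dissolved
- run time (epsilon): 20 h

* which of these there is most of at the end, counted by the D in it, epsilon (D.X.Z / E / D / L)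
* which of these there is most of at the end, counted by the D in it, beta (D.X.Z / E / D / L)
* the largest of these amounts at the end, in percent of the D charged, epsilon
* the largest of these amounts at the end, in percent of the D charged, beta

I gave each form of the catalyst a wait, so that its amount was the turnover rate times that wait. X.Z, D.X.Z and L together cost 35.6 min per turn at full D, counting the return of L. I dropped the return of X.Z, since it falls back far more slowly than it goes on. I set the forms, free Z included, equal to the Z charged, and the turnover equal to the inflow of X. That gave a dissolved X of 0.0556 M.

By this reckoning free Z waited 84.4 min for X, against 1.93 min for X.Z to meet D, so I took the turnover as near zero order in D. The inflow at that X was 0.0500 h⁻¹ of the D charge, and this is my pace, the fraction of the charge the gas delivers per hour. I replaced the curve by this mean. E was the pace times the time, less the gas still in transit: the pace times the wait, plus dissolved X as a fraction of the charge.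

Beta looks like epsilon's twin, with the same charges and so the same pace, but it stops at 12 h against 20 h. At this pace I put the gas delivered at 60.0 % of the charge in beta and 100.0 % in epsilon, so I reckoned E at 55.1 % in beta and 95.1 % in epsilon, the largest amount in both. The mean errs in the tail. At a tenth of the D charge, X.Z waits 19.3 min for D, which is still shorter than Z's wait but half as long as my whole wait. I put beta's stop at about 40.0 % of its D, before that tail, so I expected epsilon to run high and beta not.

The forecast, on the ground that "Gas transfer limits the rate", gave E at 90.5 % for epsilon and E at 55.3 % for beta. On epsilon it stood lower than I did, by 4.6 percentage points.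

The simulation gave E at 92.9 % in epsilon and E at 55.5 % in beta, so my epsilon was 2.2 points high. In epsilon, the transfer of Q had done half of its turnover by 9.83 h, about half the run. The step from D + X.Z had 20 % of its turnover behind it at 4.00 h. In the neighbour with 0.12 M of Z, the same reckoning put X at 0.111 M, moved the pace from 0.0500 h⁻¹ to 0.0308 h⁻¹, and gave E at 56.1 %. That flask computed to 58.0 % of E, with X at 0.113 M.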